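**Synthesis plan**

- Retrosynthetic cuts: C15=C15' (Wittig union of two C20 halves); C6–C7 of ring B (acetylide plus ring ketone); C6'–C7' of ring A (Sonogashira coupling of the same alkyne with an enol triflate); C11=C12 inside the shared C11 trienynol (Horner–Wadsworth–Emmons).
- Enabling feature: in ring B the fully substituted carbinol C6 lies between quaternary C1 and the carbinol C5, with the C5 and C6 oxygens cis to each other and anti to the C3 hydroxyl; in ring A the C7'≡C8' triple bond sits on C6' of the tetrasubstituted C5'=C6' alkene. One terminal alkyne and one ring ketone, each used twice, therefore supply both ring–chain bonds.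
- Forward order: no ring is built, both six-membered rings come intact from ketoisophorone. The chain block is made first (C11=C12). Ring B then follows (oxirane, C6–C7, two hydride steps, aldehyde) and, in parallel, ring A (triflate, C6'–C7', phosphonium salt). C15=C15' and desilylation come last.
- Stereochemistry: C3 and C3' come from one catalyst-controlled transfer hydrogenation. C5 comes from epoxidation anti to the C3 silyloxy group, the C4–O bond being temporary and later cut by hydride. C6 comes from acetylide attack anti to the oxirane. The E-alkenes come from the E-enynol, the E-selective phosphonate olefination, the trans-hydroalumination, and the Wittig step with thermal equilibration.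

Key step: step 7

Remark: positions are numbered as in carotenoids (unprimed on the triol half, primed on the acetylenic half). The (S,S) ligand in step 1 is the one predicted by the usual model, with the alkenyl side of the ketone in the place of the aryl group; the sense of induction is to be confirmed on 2 before scale-up.

**Ring block**

Step 1
Reactants: 1 ketoisophorone (2,6,6-trimethylcyclohex-2-ene-1,4-dione)
Product: 2 (4S)-4-hydroxy-2,6,6-trimethylcyclohex-2-en-1-one
Conditions: RuCl(p-cymene)[(S,S)-TsDPEN] (divalent ruthenium, 1 mol %), t-BuOK (1 mol %), i-PrOH, 20 °C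
Reagents that add atoms: none
Why: Noyori-type asymmetric transfer hydrogenation should reduce only the C4 carbonyl, because C1 is shielded by the gem-dimethyl carbon and the methyl-bearing alkene carbon, and the chiral ruthenium hydride sets the 4S centre that becomes C3 and C3' of the target.

Step 2
Reactants: 2 (4S)-4-hydroxy-2,6,6-trimethylcyclohex-2-en-1-one
Product: 3 (4S)-4-[(tert-butyldimethylsilyl)oxy]-2,6,6-trimethylcyclohex-2-en-1-one
Conditions: t-BuMe2SiCl, imidazole, DMF, 0 °C → rt
Reagents that add atoms: tert-butyldimethylsilyl chloride CC(C)(C)[Si](C)(C)Cl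
Why: Silylation of a secondary allylic alcohol with silyl chloride and imidazole is routine and leaves the stereocentre untouched; the bulky ether later directs the epoxidation and survives every basic and hydridic step.

**Chain block**

Step 3
Reactants: 4 (E)-3-methylpent-2-en-4-yn-1-ol
Product: 5 (E)-3-methylpent-2-en-4-ynal
Conditions: MnO2 (activated, excess), CH2Cl2, rt; filtered and used as a cold solution
Reagents that add atoms: none
Why: MnO2 oxidation of a primary allylic alcohol should give the enal without touching the terminal alkyne or the E geometry, and telescoping avoids loss of the volatile aldehyde.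

Step 4
Reactants: 5 (E)-3-methylpent-2-en-4-ynal; 6 triethyl (E)-3-methyl-4-phosphonobut-2-enoate
Product: 8 ethyl (2E,4E,6E)-3,7-dimethylnona-2,4,6-trien-8-ynoate, via lithium phosphonate carbanion 7 (not isolated)
Conditions: 6, LiN(SiMe3)2, THF, −78 °C; then 5, −78 → 0 °C
Reagents that add atoms: none
Why: The Horner–Wadsworth–Emmons reaction of the delocalised phosphonate anion with the enal should form C11=C12 with E geometry; the preformed anion is too weak a base to remove the alkyne proton, and the minor 2Z ester is expected to be removable by chromatography.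

Step 5
Reactants: 8 ethyl (2E,4E,6E)-3,7-dimethylnona-2,4,6-trien-8-ynoate
Product: 9 (2E,4E,6E)-3,7-dimethylnona-2,4,6-trien-8-yn-1-ol
Conditions: i-Bu2AlH (2.2 equiv), CH2Cl2, −78 °C; then aq. KNaC4H4O6 (potassium sodium tartrate)
Reagents that add atoms: none
Why: i-Bu2AlH reduces a conjugated ester to the allylic alcohol by 1,2-addition at low temperature and should leave the trienyne geometry intact.

**Ring B half**

Step 6
Reactants: 3 (4S)-4-[(tert-butyldimethylsilyl)oxy]-2,6,6-trimethylcyclohex-2-en-1-one
Product: 10 (1R,5S,6R)-5-[(tert-butyldimethylsilyl)oxy]-1,3,3-trimethyl-7-oxabicyclo[4.1.0]heptan-2-one (oxirane on the face opposite the silyloxy group)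
Conditions: t-BuOOH (in decane), BnMe3N+ OH− (0.2 equiv), THF, 0 °C → rt
Reagents that add atoms: tert-butyl hydroperoxide CC(C)(C)OO
Why: In this Weitz–Scheffer epoxidation the hydroperoxide anion should add to the β-carbon (later C4) anti to the neighbouring silyloxy group, and the enolate then closes the oxirane on that face, which fixes the C5–O bond anti to C3–O.

Step 7
Reactants: 10 epoxy ketone (1R,5S,6R); 9 (2E,4E,6E)-3,7-dimethylnona-2,4,6-trien-8-yn-1-ol
Product: 12 (1R,2R,5S,6R)-5-[(tert-butyldimethylsilyl)oxy]-2-[(3E,5E,7E)-9-hydroxy-3,7-dimethylnona-3,5,7-trien-1-yn-1-yl]-1,3,3-trimethyl-7-oxabicyclo[4.1.0]heptan-2-ol, via dilithio trienynol 11 (not isolated)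
Conditions: 9 (1.3 equiv), n-BuLi (2.6 equiv), THF, −78 → −20 °C; then 10, −78 → −30 °C; then H2O
Reagents that add atoms: none
Why: The acetylide carbon of 11 adds to the C6 carbonyl of 10 in a plain 1,2-addition (its alkoxide end is a spectator) and water then frees the tertiary alcohol; only the C6–C7 bond forms and no ring is closed. The closest known reaction types are the addition of lithium acetylides to 2,2,6-trisubstituted cyclohexanones and the addition of organolithium reagents to cyclic α,β-epoxy ketones on the face away from the oxirane. The one new stereocentre, C6, is governed by the oxirane: the nucleophile should approach antiperiplanar to the C5–O bond (polar Felkin–Anh), that is from the face opposite the oxirane oxygen and syn to the C5 methyl, so that the new hydroxyl lies cis to the C5 oxygen as in the target. The step needs facial selectivity and 1,2-chemoselectivity: C1 and C5 carry no hydrogen, so enolisation cannot compete, the slim sp-hybridised nucleophile fits between the gem-dimethyl carbon and the oxirane carbon, and the C6 alkoxide formed on the oxirane face cannot reach the rear of C5, so no Payne rearrangement follows. The descriptor at C6 is R at this stage and becomes S in step 8 through a change of priorities only.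

Step 8
Reactants: 12 ring B C20 propargylic epoxy alcohol
Product: 13 (1R,2S,5S,6R)-5-[(tert-butyldimethylsilyl)oxy]-2-[(1E,3E,5E,7E)-9-hydroxy-3,7-dimethylnona-1,3,5,7-tetraen-1-yl]-1,3,3-trimethyl-7-oxabicyclo[4.1.0]heptan-2-ol
Conditions: NaAlH2(OCH2CH2OMe)2 (4 equiv), THF, 0 °C → rt; then aq. KNaC4H4O6 (potassium sodium tartrate)
Reagents that add atoms: none
Why: Alkoxide-directed trans-hydroalumination of the propargylic alcohol (hydride to C7, aluminium to C8 in a five-membered aluminate) should give the E C7=C8 alkene after protonolysis; the oxirane should survive because the aluminate sits on its own face and cannot deliver hydride to the rear of C5.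

Step 9
Reactants: 13 ring B C20 epoxy tetraenyl diol
Product: 14 (1S,2R,4S)-4-[(tert-butyldimethylsilyl)oxy]-1-[(1E,3E,5E,7E)-9-hydroxy-3,7-dimethylnona-1,3,5,7-tetraen-1-yl]-2,6,6-trimethylcyclohexane-1,2-diol
Conditions: LiBHEt3 (5 equiv), THF, 0 → 40 °C; then H2O
Reagents that add atoms: none
Why: Hydride opening of a trisubstituted oxirane by LiBHEt3 is an SN2 attack at the less substituted carbon (C4, trans-diaxial by the Fürst–Plattner rule), so the C5–O bond and its configuration are kept and the tertiary C5 alcohol should result.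

Step 10
Reactants: 14 ring B C20 tetraenyl triol 3-silyl ether
Product: 15 (2E,4E,6E,8E)-9-[(1S,2R,4S)-4-[(tert-butyldimethylsilyl)oxy]-1,2-dihydroxy-2,6,6-trimethylcyclohexyl]-3,7-dimethylnona-2,4,6,8-tetraenal
Conditions: MnO2 (activated), CH2Cl2, rt, dark, short contact time
Reagents that add atoms: none
Why: MnO2 oxidises the primary allylic alcohol quickly, the two tertiary alcohols cannot be oxidised, and cleavage of the di-tertiary glycol by this reagent is far slower, so stopping at full conversion should give the polyenal alone.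

**Ring A half**

Step 11
Reactants: 3 (4S)-4-[(tert-butyldimethylsilyl)oxy]-2,6,6-trimethylcyclohex-2-en-1-one
Product: 17 (4R)-4-[(tert-butyldimethylsilyl)oxy]-2,6,6-trimethylcyclohex-1-en-1-yl trifluoromethanesulfonate, via lithium enolate 16 (not isolated)
Conditions: LiBH(s-Bu)3, THF, −78 °C; then PhNTf2, −78 °C → rt
Reagents that add atoms: N-phenylbis(trifluoromethanesulfonimide) O=S(=O)(N(c1ccccc1)S(=O)(=O)C(F)(F)F)C(F)(F)F
Why: The bulky borohydride should add in conjugate fashion because the carbonyl is blocked on both sides, and O-sulfonylation of the resulting regiodefined enolate gives the tetrasubstituted enol triflate; the stereocentre is not involved, and its descriptor turns from S to R only through a change of priorities.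

Step 12
Reactants: 17 ring A enol triflate; 9 (2E,4E,6E)-3,7-dimethylnona-2,4,6-trien-8-yn-1-ol
Product: 18 (2E,4E,6E)-9-[(4R)-4-[(tert-butyldimethylsilyl)oxy]-2,6,6-trimethylcyclohex-1-en-1-yl]-3,7-dimethylnona-2,4,6-trien-8-yn-1-ol
Conditions: Pd(PPh3)4 (zerovalent palladium, 5 mol %), CuI (copper monoiodide, 10 mol %), i-Pr2NH, DMF, rt, degassed
Reagents that add atoms: none
Why: Sonogashira coupling of an alkenyl triflate with a terminal alkyne forms C6'–C7' without touching the free allylic alcohol or the E-alkenes, and hindered cyclohexenyl triflates of this kind are established partners.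

Step 13
Reactants: 18 ring A C20 dienynyl alcohol
Product: 20 ring A C20 triphenylphosphonium bromide (CH2OH of 18 replaced by CH2–PPh3+ Br−), via allylic bromide 19 (not isolated)
Conditions: CBr4 (1.2 equiv), PPh3 (1.2 equiv), CH2Cl2, −30 → 0 °C; then PPh3 (1.5 equiv), rt, dark
Reagents that add atoms: carbon tetrabromide BrC(Br)(Br)Br; triphenylphosphine c1ccc(cc1)P(c1ccccc1)c1ccccc1
Why: Appel bromination of the primary allylic alcohol under neutral conditions, followed by SN2 displacement with triphenylphosphine, should give the salt while sparing the silyl ether and the enyne; the low temperature limits allylic transposition.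

**Union and deprotection**

Step 14
Reactants: 20 ring A C20 triphenylphosphonium bromide; 15 ring B C20 aldehyde
Product: 23 (3S,5R,6S,3'R)-3,3'-bis[(tert-butyldimethylsilyl)oxy]-7',8'-didehydro-5,6-dihydro-β,β-carotene-5,6-diol (all-E), via phosphorus ylide 21 (not isolated), via 15Z isomer 22 (not isolated)
Conditions: NaOMe, MeOH/CH2Cl2, 0 °C → rt, dark, Ar; then crude polyene in EtOAc, 75 °C, dark
Reagents that add atoms: none
Why: Wittig olefination of the allylic ylide with the polyenal forms C15=C15' as an E/Z mixture, and mild heating should convert the strained central 15Z bond into E; no iodine is used, because the cis form at C9' next to the triple bond is thermodynamically competitive.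

Step 15
Reactants: 23 all-E C40 bis-silyl ether
Product: 24 target, (3S,5R,6S,3'R)-7',8'-didehydro-5,6-dihydro-β,β-carotene-3,5,6,3'-tetrol (all-E)
Conditions: Bu4NF, THF, 0 °C → rt, dark, Ar
Reagents that add atoms: none
Why: Fluoride cleaves both secondary silyl ethers under conditions that should leave the polyene, the alkyne and the tertiary diol unchanged, and no stereocentre is touched.

**Compound list**

1 | ketoisophorone (2,6,6-trimethylcyclohex-2-ene-1,4-dione) | CC1=CC(=O)CC(C)(C)C1=O | starting material
2 | (4S)-4-hydroxy-2,6,6-trimethylcyclohex-2-en-1-one | O=C1C(C)(C)C[C@H](O)C=C1C | intermediate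
3 | (4S)-4-[(tert-butyldimethylsilyl)oxy]-2,6,6-trimethylcyclohex-2-en-1-one | O=C1C(C)(C)C[C@H](O[Si](C)(C)C(C)(C)C)C=C1C | intermediate
4 | (E)-3-methylpent-2-en-4-yn-1-ol | C#C/C(C)=C/CO | starting material
5 | (E)-3-methylpent-2-en-4-ynal | C#C/C(C)=C/C=O | intermediate
6 | triethyl (E)-3-methyl-4-phosphonobut-2-enoate | CCOC(=O)/C=C(C)/CP(=O)(OCC)OCC | starting material
7 | lithium salt of the carbanion of 6 | [Li+].CCOC(=O)/C=C(C)/[CH-]P(=O)(OCC)OCC | intermediate
8 | ethyl (2E,4E,6E)-3,7-dimethylnona-2,4,6-trien-8-ynoate | C#C/C(C)=C/C=C/C(C)=C/C(=O)OCC | intermediate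
9 | (2E,4E,6E)-3,7-dimethylnona-2,4,6-trien-8-yn-1-ol | C#C/C(C)=C/C=C/C(C)=C/CO | intermediate
10 | (1R,5S,6R)-5-[(tert-butyldimethylsilyl)oxy]-1,3,3-trimethyl-7-oxabicyclo[4.1.0]heptan-2-one | O=C1C(C)(C)C[C@H](O[Si](C)(C)C(C)(C)C)[C@H]2O[C@@]12C | intermediate
11 | O,C-dilithio derivative of 9 (lithium alkoxide and lithium acetylide) | [Li+].[Li+].[C-]#C/C(C)=C/C=C/C(C)=C/C[O-] | intermediate
12 | (1R,2R,5S,6R)-5-[(tert-butyldimethylsilyl)oxy]-2-[(3E,5E,7E)-9-hydroxy-3,7-dimethylnona-3,5,7-trien-1-yn-1-yl]-1,3,3-trimethyl-7-oxabicyclo[4.1.0]heptan-2-ol | OC/C=C(C)/C=C/C=C(C)/C#C[C@]1(O)C(C)(C)C[C@H](O[Si](C)(C)C(C)(C)C)[C@H]2O[C@@]12C | intermediate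
13 | (1R,2S,5S,6R)-5-[(tert-butyldimethylsilyl)oxy]-2-[(1E,3E,5E,7E)-9-hydroxy-3,7-dimethylnona-1,3,5,7-tetraen-1-yl]-1,3,3-trimethyl-7-oxabicyclo[4.1.0]heptan-2-ol | OC/C=C(C)/C=C/C=C(C)/C=C/[C@]1(O)C(C)(C)C[C@H](O[Si](C)(C)C(C)(C)C)[C@H]2O[C@@]12C | intermediate
14 | (1S,2R,4S)-4-[(tert-butyldimethylsilyl)oxy]-1-[(1E,3E,5E,7E)-9-hydroxy-3,7-dimethylnona-1,3,5,7-tetraen-1-yl]-2,6,6-trimethylcyclohexane-1,2-diol | OC/C=C(C)/C=C/C=C(C)/C=C/[C@]1(O)C(C)(C)C[C@H](O[Si](C)(C)C(C)(C)C)C[C@@]1(C)O | intermediate
15 | (2E,4E,6E,8E)-9-[(1S,2R,4S)-4-[(tert-butyldimethylsilyl)oxy]-1,2-dihydroxy-2,6,6-trimethylcyclohexyl]-3,7-dimethylnona-2,4,6,8-tetraenal | O=C/C=C(C)/C=C/C=C(C)/C=C/[C@]1(O)C(C)(C)C[C@H](O[Si](C)(C)C(C)(C)C)C[C@@]1(C)O | intermediate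
16 | lithium (4R)-4-[(tert-butyldimethylsilyl)oxy]-2,6,6-trimethylcyclohex-1-en-1-olate | [Li+].CC1=C([O-])C(C)(C)C[C@H](O[Si](C)(C)C(C)(C)C)C1 | intermediate
17 | (4R)-4-[(tert-butyldimethylsilyl)oxy]-2,6,6-trimethylcyclohex-1-en-1-yl trifluoromethanesulfonate | CC1=C(OS(=O)(=O)C(F)(F)F)C(C)(C)C[C@H](O[Si](C)(C)C(C)(C)C)C1 | intermediate
18 | (2E,4E,6E)-9-[(4R)-4-[(tert-butyldimethylsilyl)oxy]-2,6,6-trimethylcyclohex-1-en-1-yl]-3,7-dimethylnona-2,4,6-trien-8-yn-1-ol | CC1=C(C#C/C(C)=C/C=C/C(C)=C/CO)C(C)(C)C[C@H](O[Si](C)(C)C(C)(C)C)C1 | intermediate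
19 | allylic bromide of 18 (CH2OH replaced by CH2Br) | CC1=C(C#C/C(C)=C/C=C/C(C)=C/CBr)C(C)(C)C[C@H](O[Si](C)(C)C(C)(C)C)C1 | intermediate
20 | triphenylphosphonium bromide of 18 (CH2OH replaced by CH2–PPh3+ Br−) | CC1=C(C#C/C(C)=C/C=C/C(C)=C/C[P+](c2ccccc2)(c2ccccc2)c2ccccc2)C(C)(C)C[C@H](O[Si](C)(C)C(C)(C)C)C1.[Br-] | intermediate
21 | phosphorus ylide of 20 | CC1=C(C#C/C(C)=C/C=C/C(C)=C/C=P(c2ccccc2)(c2ccccc2)c2ccccc2)C(C)(C)C[C@H](O[Si](C)(C)C(C)(C)C)C1 | intermediate
22 | 15Z isomer of 23 | CC1=C(C#C/C(C)=C/C=C/C(C)=C/C=C\C=C(C)\C=C\C=C(C)\C=C\[C@]2(O)C(C)(C)C[C@H](O[Si](C)(C)C(C)(C)C)C[C@@]2(C)O)C(C)(C)C[C@H](O[Si](C)(C)C(C)(C)C)C1 | intermediate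
23 | (3S,5R,6S,3'R)-3,3'-bis[(tert-butyldimethylsilyl)oxy]-7',8'-didehydro-5,6-dihydro-β,β-carotene-5,6-diol, all-E | CC1=C(C#C/C(C)=C/C=C/C(C)=C/C=C/C=C(C)/C=C/C=C(C)/C=C/[C@]2(O)C(C)(C)C[C@H](O[Si](C)(C)C(C)(C)C)C[C@@]2(C)O)C(C)(C)C[C@H](O[Si](C)(C)C(C)(C)C)C1 | intermediate
24 | (3S,5R,6S,3'R)-7',8'-didehydro-5,6-dihydro-β,β-carotene-3,5,6,3'-tetrol, all-E (CNP0160593.2) | CC1=C(C#C/C(C)=C/C=C/C(C)=C/C=C/C=C(C)/C=C/C=C(C)/C=C/[C@]2(O)C(C)(C)C[C@H](O)C[C@@]2(C)O)C(C)(C)C[C@H](O)C1 | target

**Step count**

Total: 15 steps. Longest linear sequence: 9 steps (steps 1, 2, 6, 7, 8, 9, 10, 14, 15 from ketoisophorone; the chain branch through steps 3, 4, 5 is equally long).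

**Three steps most likely to fail**

Step 7. The addition may show poor facial discrimination at the C6 carbonyl, for example if lithium bridging of the carbonyl and oxirane oxygens steers the acetylide to the oxirane face, or it may stall between the two fully substituted neighbours. The fallback reverses the order of the two stereo-defining events. It sets out from enone 3 and the dilithio reagent 11: 1,2-addition to the enone gives the C20 cyclohexenyl carbinol F1. Axial attack on the half-chair with a pseudo-equatorial silyloxy group should place the hydroxyl trans to the silyloxy group, and the C6 epimers should be separable. Acetylation of the primary hydroxyl alone (Ac2O, pyridine, 0 °C) gives the monoacetate F2. Hydroxyl-directed epoxidation with VO(acac)2 and t-BuOOH then delivers oxygen to C4=C5 from the face of the C6 hydroxyl, which is also the face away from the silyloxy group, to give the epoxy acetate F3. Methanolysis (K2CO3, MeOH) brings the material back to the route at 12. In this order the cis relation of the C5 and C6 oxygens follows from the directed oxygen transfer and no longer from carbonyl facial selectivity.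

Step 9. Hydride delivery to C4 may be slow or incomplete, because the trajectory is flanked by the C3 silyloxy group and the axial C6 side chain, and the polyene may degrade on long exposure to the basic hydride.

Step 14. The olefination may end in a mixture of geometrical isomers that does not converge: the 15Z form may persist, or heating may isomerise the C9' bond next to the alkyne. The fallback replaces the ylide by a phosphonate carbanion, whose elimination is E-selective, so no heating is needed. It sets out from the allylic bromide 19, generated as in step 13: a Michaelis–Becker reaction with NaP(O)(OEt)2 in THF at 0 °C gives the C20 diethyl phosphonate F4. Deprotonation of F4 (NaH, THF) and Horner–Wadsworth–Emmons reaction with aldehyde 15 at −20 °C → rt should form C15=C15' directly as the E-alkene and return to the route at 23.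

**Further compounds**

F1 | step 7 | C20 cyclohexenyl carbinol: (4S)-4-[(tert-butyldimethylsilyl)oxy]-1-[(3E,5E,7E)-9-hydroxy-3,7-dimethylnona-3,5,7-trien-1-yn-1-yl]-2,6,6-trimethylcyclohex-2-en-1-ol, tertiary hydroxyl trans to the silyloxy group | OC/C=C(C)/C=C/C=C(C)/C#C[C@]1(O)C(C)(C)C[C@H](O[Si](C)(C)C(C)(C)C)C=C1C
F2 | step 7 | primary monoacetate of F1 | CC(=O)OC/C=C(C)/C=C/C=C(C)/C#C[C@]1(O)C(C)(C)C[C@H](O[Si](C)(C)C(C)(C)C)C=C1C
F3 | step 7 | epoxy acetate (primary acetate of 12) | CC(=O)OC/C=C(C)/C=C/C=C(C)/C#C[C@]1(O)C(C)(C)C[C@H](O[Si](C)(C)C(C)(C)C)[C@H]2O[C@@]12C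
F4 | step 14 | C20 diethyl phosphonate (CH2Br of 19 replaced by CH2–P(O)(OEt)2) | CC1=C(C#C/C(C)=C/C=C/C(C)=C/CP(=O)(OCC)OCC)C(C)(C)C[C@H](O[Si](C)(C)C(C)(C)C)C1
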